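The numbers are those of an exercise; what happens was integrated by code.

3 questions stand on this flask: the yield at the hour, the best of the changes, and the yield after alpha.

starting material 17 mM; partner 1.30 equiv; time 1.0 h

    starting material + partner → side product A (k1 = 1.9 M⁻¹ min⁻¹)
    intermediate → side product B (k2 = 0.0034 min⁻¹)
    starting material → intermediate (k3 = 0.026 min⁻¹)
    intermediate → target (k4 = 0.0032 min⁻¹)
    starting material → target (k5 = 0.016 min⁻¹)
    crystals ⇌ target, rate k6*(cs6 - [target]) while solid is left; crystals form when [target] > cs6 (cs6 = 0.22 mM, k6 = 2.4 min⁻¹)

- target and crystals together at 1.0 h, in percent of the starting material charged
- the change that raises the amount of target and crystals together at 1.0 h, in percent of the starting material charged most ("none" if none brings more than 2 percentage points) (epsilon / alpha / gamma / none)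
- amount of target and crystals together at 1.0 h, in percent of the starting material charged, after alpha

- epsilon: doubling the dissolution coefficient of step 6, all else as stated
- alpha: doubling the solubility in step 6, all else as stated
- gamma: doubling the amount of partner, all else as stated

- amounts and yields of target count crystals too
- given per volume of solution although it is solid: crystals
- run time (flask): 1.0 h

I freeze c(partner) at its charge, which makes the loss of starting material a pseudo-first-order lag. The partner step then runs at 0.0420 min⁻¹, and with the other two exits, 0.026 min⁻¹ and 0.016 min⁻¹, the total is 0.0840 min⁻¹. The time constant is 11.9 min, shorter than the 60 min of the run, so by hand nearly all of the starting material has reacted at the hour. The freeze is rough: by this reckoning the partner step takes 50.0% of the starting material, which costs the partner 38.5% of its own charge.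

The quantity I carry is the direct share, the rate constant of starting material to target divided by that total: 19.0%. The intermediate receives 31.0% and passes it on slowly at 0.0032 min⁻¹; over the 48.1 min it has on average, that adds 4.76%. My reckoning is therefore 23.8%.

Now the settings. Doubling the dissolution coefficient changes how fast target passes between solution and crystals, and doubling the solubility changes how it divides between them. No arrow takes target further, so by hand neither moves the sum. Doubling the partner raises the total to 0.126 min⁻¹, which gives 16.1%, a change of −7.7 percentage points.

The forecast gives 25.2%, none and 25.2%, starting from the words “Target does not react further”.

The simulation gives 25.0%, and 25.0% after alpha. Epsilon brings 0 points and gamma −8 points, so the answer is none.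

The reaction of starting material to target is the main reason for this yield: the run of this flask without that reaction gives 5.17% in place of 25.0%. In the neighbour flask with 6.8 mM of starting material and the same equivalents, less partner stands against the direct step, and by hand the direct share rises from 19.0% to 27.2%. That neighbour flask gives 32.4%, more than this flask, with 33.0% still held as intermediate.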